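**Strategy**

The target is a chain of three trans-2,3-diaryl-2,3-dihydrobenzofurans whose resorcinol rings A, B and C each carry the same contiguous triad: ring oxygen on C7a, furan carbon on C3a, next unit on C4. One linchpin, 5-(benzyloxy)-1,3-dibromo-2-iodobenzene, therefore builds every ring. Unit 3 is set by catalytic dynamic kinetic resolution; the chain then grows by acetophenone α-arylation and annulation. In the key step the deoxybenzoin carrying unit 3 and the linchpin give the central benzofuran in one palladium-catalysed operation: C3–C3a by enolate C-arylation at iodine, O1–C7a by enolate O-arylation at either bromine, the other bromine staying on C4. Ionic hydrogenation then relays configuration to C2 and C3.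

Key step: step 8

Remark on labels: unit 1 is the central dihydrobenzofuran (O1, C2, C3, C3a, C4 to C7, C7a; benzo ring B). Unit 2 is the stilbene-bearing one (primed atoms; benzo ring A). Unit 3 is the terminal one (double-primed atoms; benzo ring C; its 3-aryl group is ring D).

Remark on shorthand: Ar = 4-(benzyloxy)phenyl. U3 = (2R,3R)-6-(benzyloxy)-2-Ar-3-[3,5-bis(benzyloxy)phenyl]-2,3-dihydro-1-benzofuran-4-yl. U1 = (2S,3S)-6-(benzyloxy)-2-Ar-3-(U3)-2,3-dihydro-1-benzofuran-4-yl.

Remark on the chemistry: compounds 1, 5, 6 and 19 are taken as purchasable, and all ten phenols travel as benzyl ethers. The sense of the 1,4-relay in steps 9 and 12 rests on the rotamer model stated there and is the main assumption of the route.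

**Route**

Step 1
Reactants: 1 4-(benzyloxy)aniline
Product: 2 4-(benzyloxy)-2,6-dibromoaniline
Conditions: NBS (2.05 equiv), MeCN, 0 °C
Reagents that add atoms: N-bromosuccinimide, O=C1CCC(=O)N1Br
Why: Electrophilic aromatic bromination, in which the amino group outweighs the para-benzyloxy group and directs both bromine atoms to its two free ortho positions.

Step 2
Reactants: 2 4-(benzyloxy)-2,6-dibromoaniline
Product: 4 5-(benzyloxy)-1,3-dibromo-2-iodobenzene, via arenediazonium tosylate 3 (not isolated)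
Conditions: NaNO2, p-TsOH·H2O, KI, MeCN/H2O, 10 °C to rt
Reagents that add atoms: potassium iodide, [K+].[I-]; sodium nitrite, [Na+].[O-]N=O (nitrogen of 3 only); p-toluenesulfonic acid, Cc1ccc(S(=O)(=O)O)cc1 (counter-ion of 3 only)
Why: Diazotisation and Sandmeyer-type iodo-dediazoniation, which needs no copper because iodide itself reduces the diazonium ion, puts iodine exactly between the two bromine atoms and para to the benzyloxy group.

Step 3
Reactants: 5 1,3-bis(benzyloxy)-5-bromobenzene; 6 1-[4-(benzyloxy)phenyl]ethanone (1.3 equiv)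
Product: 7 1-Ar-2-[3,5-bis(benzyloxy)phenyl]ethanone
Conditions: Pd2(dba)3 (1 mol %), Xantphos (2.4 mol %), NaOtBu, THF, 70 °C
Reagents that add atoms: none
Why: Palladium-catalysed ketone α-arylation (Buchwald–Hartwig type) of the methyl ketone with an unhindered aryl bromide, kept at mono-arylation by the wide-bite-angle ligand and the excess of 6.

Step 4
Reactants: 7 1-Ar-2-[3,5-bis(benzyloxy)phenyl]ethanone; 4 5-(benzyloxy)-1,3-dibromo-2-iodobenzene (1.0 equiv)
Product: 8 (±)-1-Ar-2-[4-(benzyloxy)-2,6-dibromophenyl]-2-[3,5-bis(benzyloxy)phenyl]ethanone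
Conditions: Pd2(dba)3 (2.5 mol %), Xantphos (6 mol %), NaOtBu (2.2 equiv), THF, 50 °C
Reagents that add atoms: none
Why: The same enolate α-arylation run on the C–I bond only: at 50 °C zerovalent palladium should not insert into the hindered ortho C–Br bonds and the O-arylation that leads to a benzofuran should not start, so the racemic, readily enolised triaryl ketone is isolated.

Step 5
Reactants: 8 (±)-1-Ar-2-[4-(benzyloxy)-2,6-dibromophenyl]-2-[3,5-bis(benzyloxy)phenyl]ethanone
Product: 9 (1R,2R)-1-Ar-2-[4-(benzyloxy)-2,6-dibromophenyl]-2-[3,5-bis(benzyloxy)phenyl]ethanol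
Conditions: RuCl[(R,R)-TsDPEN](p-cymene) (3 mol %), HCO2H/Et3N (5:2), DMF, 40 °C
Reagents that add atoms: none
Why: Noyori–Ikariya asymmetric transfer hydrogenation under dynamic kinetic resolution: the α,α-diaryl ketone racemises through its enol in the amine medium, the (R,R) catalyst delivers hydride to the carbonyl face that gives the R carbinol (C2''), and the enantiomer of 8 that keeps the bulky 2,6-dibromoaryl group anti to the incoming hydride (Felkin–Anh arrangement) should be reduced faster, which sets C3'' as R.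

Step 6
Reactants: 9 (1R,2R)-1-Ar-2-[4-(benzyloxy)-2,6-dibromophenyl]-2-[3,5-bis(benzyloxy)phenyl]ethanol
Product: 10 (2R,3R)-6-(benzyloxy)-2-Ar-3-[3,5-bis(benzyloxy)phenyl]-4-bromo-2,3-dihydro-1-benzofuran (U3 bromide)
Conditions: CuI (10 mol %), 3,4,7,8-tetramethyl-1,10-phenanthroline (20 mol %), Cs2CO3, toluene, 110 °C
Reagents that add atoms: none
Why: Intramolecular Ullmann-type C–O coupling (5-exo closure) of the secondary alkoxide onto either of the two equivalent ortho bromides; no bond to a stereocenter is broken, so the (1R,2R) alcohol maps onto the trans (2R,3R) ring, and the second bromide is left on C4''.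

Step 7
Reactants: 10 U3 bromide; 6 1-[4-(benzyloxy)phenyl]ethanone (2 equiv)
Product: 11 1-Ar-2-(U3)ethanone
Conditions: Pd2(dba)3 (2 mol %), XPhos (8 mol %), NaOtBu, toluene, 80 °C
Reagents that add atoms: none
Why: Palladium-catalysed α-arylation of the methyl ketone by the hindered C4'' bromide, for which a bulky biaryl phosphine is chosen; the product is too hindered to be arylated again and the ether-type stereocenters are inert to NaOtBu.

Step 8
Reactants: 11 1-Ar-2-(U3)ethanone; 4 5-(benzyloxy)-1,3-dibromo-2-iodobenzene (1.2 equiv)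
Product: 13 6-(benzyloxy)-2-Ar-4-bromo-3-(U3)-1-benzofuran, via dibromoaryl ketone 12 (not isolated)
Conditions: Pd(OAc)2 (10 mol %), DPEphos (12 mol %), Cs2CO3 (3 equiv), o-xylene, 80 °C then 130 °C
Reagents that add atoms: none
Why: Zerovalent palladium inserts into the C–I bond of 4, the cesium enolate of 11 transmetalates and C–C reductive elimination gives α-aryl ketone 12 (new C3a–C3 bond); 12 is more acidic than 11, so its enolate forms at once, a second oxidative addition into one of the two equivalent ortho C–Br bonds gives a six-membered oxapalladacycle, and C–O reductive elimination closes the furan (new O1–C7a bond). The closest known reaction type is the palladium-catalysed coupling of benzyl ketones with ortho-dihaloarenes to 2,3-diarylbenzofurans, that is, enolate α-arylation followed by intramolecular enolate O-arylation. The only ring closed is the five-membered furan (O1, C2, C3, C3a, C7a), formally a 5-exo attack of the enolate oxygen on the arylpalladium carbon. No stereocenter is formed: C2 and C3 stay at the enol-ether level until step 9, and the two stereocenters of unit 3 carry no acidic hydrogen and should survive Cs2CO3. The step needs iodide-before-bromide chemoselectivity (secured by the halogen order), C- before O-arylation of the first enolate (normal for palladium enolates) and sparing of the second bromide, which ends on C4; the local symmetry of 4 makes either bromide acceptable for the closure, and the peri 3-aryl group shields the one that survives. A slight excess of 4 and a stop at full conversion of 11 should limit a second coupling or a direct arylation at C4–Br.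

Step 9
Reactants: 13 6-(benzyloxy)-2-Ar-4-bromo-3-(U3)-1-benzofuran
Product: 14 (2S,3S)-6-(benzyloxy)-2-Ar-4-bromo-3-(U3)-2,3-dihydro-1-benzofuran (U1 bromide)
Conditions: Et3SiH (6 equiv), CF3CO2H/CH2Cl2 (1:4), 0 °C
Reagents that add atoms: none
Why: Ionic hydrogenation of a 2-aryl benzofuran (C3 protonation to the oxygen- and aryl-stabilised C2 cation, then hydride transfer from silicon), with reversible acid opening at C2 letting the 2-aryl group settle trans to the 3-aryl group; C3 is set by 1,4-relay from unit 3, because in the rotamer about the hindered C3–C4'' bond that keeps ring D over the brominated benzo ring and away from the twisted C2 aryl group, the fused ring of unit 3 (C3a''–C3'') covers one face of C3, so the proton should enter from the other face and give 3S and hence (2S,3S).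

Step 10
Reactants: 14 U1 bromide; 6 1-[4-(benzyloxy)phenyl]ethanone (2 equiv)
Product: 15 1-Ar-2-(U1)ethanone
Conditions: Pd2(dba)3 (2 mol %), XPhos (8 mol %), NaOtBu, toluene, 80 °C
Reagents that add atoms: none
Why: Second palladium-catalysed α-arylation of 6, now by the C4 bromide of unit 1, under the conditions of step 7; no stereocenter is touched.

Step 11
Reactants: 15 1-Ar-2-(U1)ethanone; 4 5-(benzyloxy)-1,3-dibromo-2-iodobenzene (1.2 equiv)
Product: 17 6-(benzyloxy)-2-Ar-4-bromo-3-(U1)-1-benzofuran, via dibromoaryl ketone 16 (not isolated)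
Conditions: Pd(OAc)2 (10 mol %), DPEphos (12 mol %), Cs2CO3 (3 equiv), o-xylene, 80 °C then 130 °C
Reagents that add atoms: none
Why: Repeat of the benzofuran annulation of step 8 (enolate C-arylation at iodine, then enolate O-arylation at one of the equivalent bromides through a six-membered oxapalladacycle), which builds ring A with its C4' bromide and forms no stereocenter.

Step 12
Reactants: 17 6-(benzyloxy)-2-Ar-4-bromo-3-(U1)-1-benzofuran
Product: 18 (2R,3R)-6-(benzyloxy)-2-Ar-4-bromo-3-(U1)-2,3-dihydro-1-benzofuran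
Conditions: Et3SiH (6 equiv), CF3CO2H/CH2Cl2 (1:4), 0 °C
Reagents that add atoms: none
Why: Ionic hydrogenation as in step 9 in the mirror-image situation: unit 1 (2S,3S) is fused to the 3-aryl ring B and should shield the opposite face, so protonation should set C3' as R, and hydride transfer with acid equilibration at C2' gives the trans (2'R,3'R) ring.

Step 13
Reactants: 19 3,4-bis(benzyloxy)benzaldehyde
Product: 20 1,2-bis(benzyloxy)-4-ethenylbenzene
Conditions: Ph3PCH3Br, KOtBu, THF, 0 °C to rt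
Reagents that add atoms: methyltriphenylphosphonium bromide, C[P+](c1ccccc1)(c1ccccc1)c1ccccc1.[Br-]
Why: Wittig methylenation of the aromatic aldehyde with the unstabilised ylide made in the flask.

Step 14
Reactants: 18 (2R,3R)-6-(benzyloxy)-2-Ar-4-bromo-3-(U1)-2,3-dihydro-1-benzofuran; 20 1,2-bis(benzyloxy)-4-ethenylbenzene
Product: 21 (2R,3R)-6-(benzyloxy)-2-Ar-4-{(E)-2-[3,4-bis(benzyloxy)phenyl]ethenyl}-3-(U1)-2,3-dihydro-1-benzofuran
Conditions: Pd2(dba)3 (2.5 mol %), P(t-Bu)3·HBF4 (10 mol %), Cs2CO3, dioxane, 100 °C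
Reagents that add atoms: none
Why: Mizoroki–Heck reaction of the hindered aryl bromide with the styrene, in which syn insertion at the unsubstituted alkene carbon and syn β-hydride elimination give the E-stilbene.

Step 15
Reactants: 21 deca-O-benzyl ether of the target
Product: 22 CNP0099535.1 (target)
Conditions: BCl3 (30 equiv), pentamethylbenzene (30 equiv), CH2Cl2, −78 °C; MeOH quench
Reagents that add atoms: none
Why: Lewis-acid cleavage of all ten benzyl ethers at low temperature with pentamethylbenzene as a non-basic benzyl-cation scavenger, chosen because hydrogenolysis would reduce the stilbene; the stereocenters are not involved.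

**Compound list**

1 | 4-(benzyloxy)aniline | Nc1ccc(OCc2ccccc2)cc1 | starting material
2 | 4-(benzyloxy)-2,6-dibromoaniline | Nc1c(Br)cc(OCc2ccccc2)cc1Br | intermediate
3 | 4-(benzyloxy)-2,6-dibromobenzenediazonium 4-methylbenzenesulfonate | N#[N+]c1c(Br)cc(OCc2ccccc2)cc1Br.Cc1ccc(S(=O)(=O)[O-])cc1 | intermediate
4 | 5-(benzyloxy)-1,3-dibromo-2-iodobenzene (linchpin) | Ic1c(Br)cc(OCc2ccccc2)cc1Br | intermediate
5 | 1,3-bis(benzyloxy)-5-bromobenzene | Brc1cc(OCc2ccccc2)cc(OCc2ccccc2)c1 | starting material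
6 | 1-[4-(benzyloxy)phenyl]ethanone | CC(=O)c1ccc(OCc2ccccc2)cc1 | starting material
7 | 1-Ar-2-[3,5-bis(benzyloxy)phenyl]ethanone | O=C(Cc1cc(OCc2ccccc2)cc(OCc2ccccc2)c1)c1ccc(OCc2ccccc2)cc1 | intermediate
8 | (±)-1-Ar-2-[4-(benzyloxy)-2,6-dibromophenyl]-2-[3,5-bis(benzyloxy)phenyl]ethanone | O=C(c1ccc(OCc2ccccc2)cc1)C(c1cc(OCc2ccccc2)cc(OCc2ccccc2)c1)c1c(Br)cc(OCc2ccccc2)cc1Br | intermediate
9 | (1R,2R)-1-Ar-2-[4-(benzyloxy)-2,6-dibromophenyl]-2-[3,5-bis(benzyloxy)phenyl]ethanol | O[C@@H](c1ccc(OCc2ccccc2)cc1)[C@H](c1cc(OCc2ccccc2)cc(OCc2ccccc2)c1)c1c(Br)cc(OCc2ccccc2)cc1Br | intermediate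
10 | (2R,3R)-6-(benzyloxy)-2-Ar-3-[3,5-bis(benzyloxy)phenyl]-4-bromo-2,3-dihydro-1-benzofuran (U3 bromide) | Brc1cc(OCc2ccccc2)cc2c1[C@@H](c1cc(OCc3ccccc3)cc(OCc3ccccc3)c1)[C@H](c1ccc(OCc3ccccc3)cc1)O2 | intermediate
11 | 1-Ar-2-(U3)ethanone | O=C(Cc1cc(OCc2ccccc2)cc2c1[C@@H](c1cc(OCc3ccccc3)cc(OCc3ccccc3)c1)[C@H](c1ccc(OCc3ccccc3)cc1)O2)c1ccc(OCc2ccccc2)cc1 | intermediate
12 | 1-Ar-2-[4-(benzyloxy)-2,6-dibromophenyl]-2-(U3)ethanone (both epimers at the new methine) | O=C(c1ccc(OCc2ccccc2)cc1)C(c1c(Br)cc(OCc2ccccc2)cc1Br)c1cc(OCc2ccccc2)cc2c1[C@@H](c1cc(OCc3ccccc3)cc(OCc3ccccc3)c1)[C@H](c1ccc(OCc3ccccc3)cc1)O2 | intermediate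
13 | 6-(benzyloxy)-2-Ar-4-bromo-3-(U3)-1-benzofuran | Brc1cc(OCc2ccccc2)cc2oc(-c3ccc(OCc4ccccc4)cc3)c(-c3cc(OCc4ccccc4)cc4c3[C@@H](c3cc(OCc5ccccc5)cc(OCc5ccccc5)c3)[C@H](c3ccc(OCc5ccccc5)cc3)O4)c12 | intermediate
14 | (2S,3S)-6-(benzyloxy)-2-Ar-4-bromo-3-(U3)-2,3-dihydro-1-benzofuran (U1 bromide) | O(Cc1ccccc1)c1ccc([C@H]2Oc3cc(OCc4ccccc4)cc(Br)c3[C@@H]2c2cc(OCc4ccccc4)cc3c2[C@@H](c2cc(OCc4ccccc4)cc(OCc4ccccc4)c2)[C@H](c2ccc(OCc4ccccc4)cc2)O3)cc1 | intermediate
15 | 1-Ar-2-(U1)ethanone | O(Cc1ccccc1)c1ccc([C@H]2Oc3cc(OCc4ccccc4)cc(CC(=O)c4ccc(OCc5ccccc5)cc4)c3[C@@H]2c2cc(OCc4ccccc4)cc3c2[C@@H](c2cc(OCc4ccccc4)cc(OCc4ccccc4)c2)[C@H](c2ccc(OCc4ccccc4)cc2)O3)cc1 | intermediate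
16 | 1-Ar-2-[4-(benzyloxy)-2,6-dibromophenyl]-2-(U1)ethanone (both epimers at the new methine) | O(Cc1ccccc1)c1ccc([C@H]2Oc3cc(OCc4ccccc4)cc(C(C(=O)c4ccc(OCc5ccccc5)cc4)c4c(Br)cc(OCc5ccccc5)cc4Br)c3[C@@H]2c2cc(OCc4ccccc4)cc3c2[C@@H](c2cc(OCc4ccccc4)cc(OCc4ccccc4)c2)[C@H](c2ccc(OCc4ccccc4)cc2)O3)cc1 | intermediate
17 | 6-(benzyloxy)-2-Ar-4-bromo-3-(U1)-1-benzofuran | Brc1cc(OCc2ccccc2)cc2oc(-c3ccc(OCc4ccccc4)cc3)c(-c3cc(OCc4ccccc4)cc4c3[C@H](c3cc(OCc5ccccc5)cc5c3[C@@H](c3cc(OCc6ccccc6)cc(OCc6ccccc6)c3)[C@H](c3ccc(OCc6ccccc6)cc3)O5)[C@@H](c3ccc(OCc5ccccc5)cc3)O4)c12 | intermediate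
18 | (2R,3R)-6-(benzyloxy)-2-Ar-4-bromo-3-(U1)-2,3-dihydro-1-benzofuran | Brc1cc(OCc2ccccc2)cc2c1[C@@H](c1cc(OCc3ccccc3)cc3c1[C@H](c1cc(OCc4ccccc4)cc4c1[C@@H](c1cc(OCc5ccccc5)cc(OCc5ccccc5)c1)[C@H](c1ccc(OCc5ccccc5)cc1)O4)[C@@H](c1ccc(OCc4ccccc4)cc1)O3)[C@H](c1ccc(OCc3ccccc3)cc1)O2 | intermediate
19 | 3,4-bis(benzyloxy)benzaldehyde | O=Cc1ccc(OCc2ccccc2)c(OCc2ccccc2)c1 | starting material
20 | 1,2-bis(benzyloxy)-4-ethenylbenzene | C=Cc1ccc(OCc2ccccc2)c(OCc2ccccc2)c1 | intermediate
21 | (2R,3R)-6-(benzyloxy)-2-Ar-4-{(E)-2-[3,4-bis(benzyloxy)phenyl]ethenyl}-3-(U1)-2,3-dihydro-1-benzofuran (deca-O-benzyl ether of the target) | O(Cc1ccccc1)c1ccc(/C=C/c2cc(OCc3ccccc3)cc3c2[C@@H](c2cc(OCc4ccccc4)cc4c2[C@H](c2cc(OCc5ccccc5)cc5c2[C@@H](c2cc(OCc6ccccc6)cc(OCc6ccccc6)c2)[C@H](c2ccc(OCc6ccccc6)cc2)O5)[C@@H](c2ccc(OCc5ccccc5)cc2)O4)[C@H](c2ccc(OCc4ccccc4)cc2)O3)cc1OCc1ccccc1 | intermediate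
22 | CNP0099535.1, the decaphenol (21 with hydrogen in place of every benzyl group) | Oc1ccc([C@H]2Oc3cc(O)cc([C@@H]4c5c(/C=C/c6ccc(O)c(O)c6)cc(O)cc5O[C@H]4c4ccc(O)cc4)c3[C@@H]2c2cc(O)cc3c2[C@@H](c2cc(O)cc(O)c2)[C@H](c2ccc(O)cc2)O3)cc1 | target

**Totals and risks**

Total step count: 15. Longest linear sequence: 13 steps (steps 1, 2, 4 to 12, 14 and 15).

Most likely to fail, first: step 8 (and its repeat, step 11). The intermolecular C-arylation joins a 2,6-dibrominated arylpalladium species to an α-aryl enolate that itself carries an ortho substituent, and it may stall. The surviving bromide may also be consumed by a second coupling or by intramolecular direct arylation. The fallback sets out from 11 and 4 and comes back at 13. Compound 4 is oxidised (mCPBA, p-TsOH·H2O, then 1,3,5-trimethoxybenzene, CH2Cl2/CF3CH2OH) to [4-(benzyloxy)-2,6-dibromophenyl](2,4,6-trimethoxyphenyl)iodonium 4-methylbenzenesulfonate F1. The potassium enolate of 11 (KOtBu, THF, 0 °C) is then C-arylated by this salt without a transition metal (ligand coupling on iodine, the ortho-disubstituted aryl group being the one transferred), which gives 12 as an isolated compound. A separate copper-catalysed enolate O-arylation (CuI, 1,10-phenanthroline, Cs2CO3, DMF, 100 °C) closes the furan and rejoins the route at 13.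

Second: step 9 (and its mirror, step 12). Facial selectivity in the protonation at C3 may be poor or opposite if the rotamer model does not hold. The acid may also cause ionic hydrogenolysis of the benzylic C2–O and C2''–O bonds or Friedel–Crafts capture of the opened cations. The fallback sets out from 12 (isolated by running step 8 at 50 °C as in step 4, or by the iodonium route above) and comes back at 14. Transfer hydrogenation under dynamic kinetic resolution with RuCl[(S,S)-TsDPEN](p-cymene) in HCO2H/Et3N should give (1S,2S)-1-Ar-2-[4-(benzyloxy)-2,6-dibromophenyl]-2-(U3)ethanol F2, with both centers under reagent control. Copper-catalysed intramolecular O-arylation as in step 6 then gives 14 with retention.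

Third: step 15. Ten ether cleavages must all go to completion while the Lewis acid can ionise the 2-aryl C–O bonds, and the stilbene can then cyclise onto the resulting cations. The fallback sets out from 18 and comes back at 22; it moves the acid step ahead of the stilbene. Compound 18 is debenzylated (BCl3, pentamethylbenzene, CH2Cl2, −78 °C) to the octaphenol (2R,3R)-4-bromo-2-(4-hydroxyphenyl)-3-(octa-O-debenzylated U1)-2,3-dihydro-1-benzofuran-6-ol F3. Purchased 3,4-bis(tert-butyldimethylsilyloxy)benzaldehyde is methylenated (Ph3PCH3Br, KOtBu, THF) to 1,2-bis(tert-butyldimethylsilyloxy)-4-ethenylbenzene F4. Mizoroki–Heck coupling of the two (Pd2(dba)3, P(t-Bu)3·HBF4, Et3N, DMF, 90 °C) gives the 3,4-bis-O-(tert-butyldimethylsilyl) ether of the target F5. Buffered fluoride (TBAF, AcOH, THF, 0 °C) then frees the catechol and arrives at 22.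

Further compounds
F1 | step 8 | [4-(benzyloxy)-2,6-dibromophenyl](2,4,6-trimethoxyphenyl)iodonium 4-methylbenzenesulfonate | COc1cc(OC)c([I+]c2c(Br)cc(OCc3ccccc3)cc2Br)c(OC)c1.Cc1ccc(S(=O)(=O)[O-])cc1
F2 | step 9 | (1S,2S)-1-Ar-2-[4-(benzyloxy)-2,6-dibromophenyl]-2-(U3)ethanol | O[C@H](c1ccc(OCc2ccccc2)cc1)[C@@H](c1cc(OCc2ccccc2)cc2c1[C@@H](c1cc(OCc3ccccc3)cc(OCc3ccccc3)c1)[C@H](c1ccc(OCc3ccccc3)cc1)O2)c1c(Br)cc(OCc2ccccc2)cc1Br
F3 | step 15 | octaphenol bromide (18 with hydrogen in place of every benzyl group) | Brc1cc(O)cc2c1[C@@H](c1cc(O)cc3c1[C@H](c1cc(O)cc4c1[C@@H](c1cc(O)cc(O)c1)[C@H](c1ccc(O)cc1)O4)[C@@H](c1ccc(O)cc1)O3)[C@H](c1ccc(O)cc1)O2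
F4 | step 15 | 1,2-bis(tert-butyldimethylsilyloxy)-4-ethenylbenzene | C=Cc1ccc(O[Si](C)(C)C(C)(C)C)c(O[Si](C)(C)C(C)(C)C)c1
F5 | step 15 | 3,4-bis-O-(tert-butyldimethylsilyl) ether of the target (silyl groups on the catechol oxygens) | CC(C)(C)[Si](C)(C)Oc1ccc(/C=C/c2cc(O)cc3c2[C@@H](c2cc(O)cc4c2[C@H](c2cc(O)cc5c2[C@@H](c2cc(O)cc(O)c2)[C@H](c2ccc(O)cc2)O5)[C@@H](c2ccc(O)cc2)O4)[C@H](c2ccc(O)cc2)O3)cc1O[Si](C)(C)C(C)(C)C
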